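**Plan**
Prostanoid numbering is used: C1 is the ester carbon, C7 the acetoxy carbon, C8–C12 the ring, C9 the ketone, C10 the iodinated carbon, C12 the carbinol. The retrosynthesis takes C10–I, the C9 ketone and the free 12-OH back to a 9,12-bis-silyl ether, then cuts C6–C7, then C12–C13, then C7–C8.
Forward, the ring is bought as (S)-4-silyloxycyclopentenone (carbonyl = C12, carbinol = C9). C7 is added at C8 by a formaldehyde aldol, the oct-2-ynyl chain at C12 by 1,2-addition, and the C1–C6 chain at C7 last; enone, iodine and free 12-OH follow.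
Enabling feature: C7 is the carbinol carbon of a secondary cis-allylic alcohol attached to ring carbon C8. It can therefore come from a C8–CH2–O carbamate whose pro-S hydrogen is replaced by the cis-alkenyl group of a boronate (lithiation, borylation, 1,2-shift from boron to C7, oxidation).
Stereochemistry: C9 (commercial) directs C8 (trans aldol), C8 directs C12 (addition anti to the C8 substituent), and C7 comes from (−)-sparteine; C9 is erased by the late oxidation.
The cis alkenes come from syn semihydrogenation of the C14 alkyne and from trans-hydroboration of a terminal alkyne, whose geometry survives the key step.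

Key step: step 9

Assumption: (S)-4-(tert-butyldimethylsilyloxy)cyclopent-2-en-1-one is taken as a commercial enantiopure compound (silyl ether of (S)-4-hydroxycyclopent-2-enone).

**Step 1**
Reactants: 1 (S)-4-(tert-butyldimethylsilyloxy)cyclopent-2-en-1-one; 2 formaldehyde
Product: 4 trans-4-silyloxy-5-(hydroxymethyl)cyclopentenone, via lithium dienolate 3 (not isolated)
Conditions: LiN(iPr)2, THF, −78 °C; CH2O gas (cracked paraformaldehyde), −78 °C; aq. NH4Cl
Reagents that add atoms: none
Why: Kinetic deprotonation at the saturated α'-carbon (C8) and aldol addition to formaldehyde anti to the neighbouring silyloxy group should set C8 trans to C9, and loss of silanolate is not expected at −78 °C because it would give an antiaromatic cyclopentadienone.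

**Step 2**
Reactants: 4 trans-4-silyloxy-5-(hydroxymethyl)cyclopentenone
Product: 5 primary TES ether
Conditions: Et3SiCl, imidazole, CH2Cl2, 0 °C
Reagents that add atoms: chlorotriethylsilane CC[Si](Cl)(CC)CC
Why: Standard imidazole-promoted silylation of the primary alcohol stops retro-aldol and dehydration of the β-hydroxy ketone and leaves a non-chelating, purely steric substituent on C8 for the next step.

**Step 3**
Reactants: 5 primary TES ether; 6 1-bromooct-2-yne
Product: 8 tertiary homopropargylic alcohol, via allenylzinc bromide 7 (not isolated)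
Conditions: Zn dust (activated), THF, 0 °C; then 5, −20 → 0 °C; aq. NH4Cl
Reagents that add atoms: none
Why: Barbier-type propargylation in which the allenylzinc bromide adds 1,2 to the enone carbonyl through a six-membered SE2' transition state at its CH2 terminus, approaching anti to the adjacent C8 substituent (1,2-induction expected to outweigh the remote 9-silyloxy group) so that C13 ends up trans to C7 and C12 has the target configuration.

**Step 4**
Reactants: 8 tertiary homopropargylic alcohol
Product: 9 tertiary TBS ether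
Conditions: tBuMe2SiOTf, 2,6-lutidine, CH2Cl2, 0 °C → rt
Reagents that add atoms: tert-butyldimethylsilyl trifluoromethanesulfonate CC(C)(C)[Si](C)(C)OS(=O)(=O)C(F)(F)F
Why: Silyl triflate silylation reaches the hindered tertiary alcohol, and the resulting tertiary TBS ether is the most robust protecting group in the molecule, which later allows the secondary 9-O-TBS group to be removed first.

**Step 5**
Reactants: 9 tertiary TBS ether
Product: 10 (Z)-oct-2-enyl compound
Conditions: H2 (1 atm), Pd/CaCO3 poisoned with Pb(OAc)2 (Lindlar catalyst), quinoline, hexane/EtOAc, rt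
Reagents that add atoms: none
Why: Lindlar semihydrogenation adds hydrogen syn to the internal alkyne to give the cis C14=C15 alkene, while the ring alkene, flanked by a quaternary and a silyloxy-bearing carbon, should be too hindered to be reduced.

**Step 6**
Reactants: 10 (Z)-oct-2-enyl compound
Product: 11 primary alcohol
Conditions: PPTS (cat.), MeOH/CH2Cl2, 0 °C
Reagents that add atoms: none
Why: Acid-catalysed methanolysis should cleave the unhindered primary TES ether much faster than the secondary and tertiary TBS ethers (selective desilylation).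

**Step 7**
Reactants: 11 primary alcohol
Product: 12 N,N-diisopropylcarbamate
Conditions: iPr2NCOCl, Et3N, DMAP (cat.), CH2Cl2, reflux
Reagents that add atoms: N,N-diisopropylcarbamoyl chloride CC(C)N(C(C)C)C(Cl)=O
Why: Carbamoylation of the primary alcohol installs the hindered carbamate that directs and stabilises α-lithiation at C7 and later serves as the leaving group.

**Step 8**
Reactants: 13 methyl hex-5-ynoate
Product: 14 (Z)-alkenyl pinacol boronate
Conditions: pinacolborane, [Rh(cod)Cl]2 (cat.), P(iPr)3, Et3N, cyclohexane, rt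
Reagents that add atoms: pinacolborane CC1(C)OBOC1(C)C
Why: Rhodium-catalysed formal trans-hydroboration of a terminal alkyne (through a rhodium vinylidene) delivers the (Z)-1-alkenylboronate, and the ester is inert to pinacolborane under these conditions.

**Step 9**
Reactants: 12 N,N-diisopropylcarbamate; 14 (Z)-alkenyl pinacol boronate
Product: 18 (7S)-allylic alcohol, via lithiated carbamate 15 (not isolated), via boronate complex 16 (not isolated), via allylic boronic ester 17 (not isolated)
Conditions: s-BuLi, (−)-sparteine, Et2O, −78 °C; then 14, −78 °C; MgBr2·OEt2, −78 → 35 °C; then 30% H2O2, aq. NaHCO3, THF, 0 °C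
Reagents that add atoms: hydrogen peroxide OO
Why: s-BuLi/(−)-sparteine removes the pro-S hydrogen of the O–CH2 group of 12 to give the dipole-stabilised organolithium 15, which boronate 14 captures with retention to give ate complex 16; on warming with MgBr2 the cis-alkenyl group migrates from boron to C7 with inversion while the carbamate leaves (1,2-metallate rearrangement) to give 17, which H2O2 oxidises with retention to 18. The closest known reaction type is the sparteine-mediated lithiation–borylation–oxidation of primary alkyl carbamates with alkenyl pinacol boronates, a reagent-controlled route to secondary allylic alcohols. No ring is closed. The only new stereocentre, C7, is controlled by the chiral diamine (choice of the pro-S hydrogen) and by the stereospecific retention–inversion–retention sequence, which together should give the 7S configuration, while the C5=C6 geometry is carried over because the alkenyl carbon migrates with retention. The step needs site selectivity for the hydrogens next to the carbamate oxygen and attack on boron in preference to the methyl ester, which carbamate-directed deprotonation and the much faster ate-complex formation at −78 °C should secure. C7 reacts at the alcohol oxidation level, so the base-labile β,β'-bis(silyloxy) aldehyde is never made.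

**Step 10**
Reactants: 18 (7S)-allylic alcohol
Product: 19 C7 acetate
Conditions: Ac2O, pyridine, DMAP (cat.), CH2Cl2, 0 °C
Reagents that add atoms: acetic anhydride CC(=O)OC(C)=O
Why: DMAP-catalysed acetylation of the only free hydroxyl group installs the C7 acetate with retention.

**Step 11**
Reactants: 19 C7 acetate
Product: 20 C9 allylic alcohol
Conditions: HF·pyridine, pyridine, THF, 0 °C → rt
Reagents that add atoms: none
Why: Fluoride-mediated desilylation should be far faster at the secondary allylic 9-O-TBS group than at the tertiary 12-O-TBS group next to the quaternary carbon, and the buffered acidic medium should prevent acetyl migration.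

**Step 12**
Reactants: 20 C9 allylic alcohol
Product: 21 enone
Conditions: Dess–Martin periodinane, pyridine, CH2Cl2, 0 °C
Reagents that add atoms: none
Why: Dess–Martin oxidation of the secondary allylic alcohol gives the enone under near-neutral conditions and erases the C9 stereocentre without touching the tertiary silyl ether or the β-acetoxy group.

**Step 13**
Reactants: 21 enone
Product: 22 α-iodoenone
Conditions: I2, pyridine/CH2Cl2 (1:1), 0 °C → rt
Reagents that add atoms: iodine II
Why: Baylis–Hillman-type α-iodination (pyridine adds to C11, the enolate is iodinated at C10, pyridine is lost again) is selective for the enone over the isolated alkenes, the 12-O-TBS group rules out iodoetherification onto C14=C15, and pyridine at 0 °C should be too weak a base to eliminate the C7 acetate.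

**Step 14**
Reactants: 22 α-iodoenone
Product: 23 target
Conditions: 48% aq. HF, MeCN, 0 °C → rt
Reagents that add atoms: none
Why: Acidic fluoride cleavage of the tertiary silyl ether avoids basic conditions, under which the β-acetoxy ketone would eliminate.

**Compound list**
1 | (S)-4-(tert-butyldimethylsilyloxy)cyclopent-2-en-1-one | O=C1C=C[C@@H](O[Si](C)(C)C(C)(C)C)C1 | starting material
2 | formaldehyde (monomer, gas from cracked commercial paraformaldehyde) | C=O | starting material
3 | lithium dienolate of 1 (lithium 4-(tert-butyldimethylsilyloxy)cyclopenta-1,5-dien-1-olate; enolate carbon = future C8) | [Li]OC1=C[C@H](O[Si](C)(C)C(C)(C)C)C=C1 | intermediate (not isolated)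
4 | (4R,5S)-4-(tert-butyldimethylsilyloxy)-5-(hydroxymethyl)cyclopent-2-en-1-one (4,5-trans; CH2OH carbon = C7) | O=C1C=C[C@@H](O[Si](C)(C)C(C)(C)C)[C@@H]1CO | intermediate
5 | (4R,5S)-4-(tert-butyldimethylsilyloxy)-5-[(triethylsilyloxy)methyl]cyclopent-2-en-1-one | O=C1C=C[C@@H](O[Si](C)(C)C(C)(C)C)[C@@H]1CO[Si](CC)(CC)CC | intermediate
6 | 1-bromooct-2-yne | CCCCCC#CCBr | starting material
7 | (octa-1,2-dien-3-yl)zinc bromide (allenyl form of the oct-2-ynylzinc reagent) | CCCCCC(=C=C)[Zn]Br | intermediate (not isolated)
8 | 4-(tert-butyldimethylsilyloxy)-1-(oct-2-yn-1-yl)-5-[(triethylsilyloxy)methyl]cyclopent-2-en-1-ol; ring C1 = C12, C4 = C9, C5 = C8; 1-OH cis to the C5 CH2O group, octynyl trans to it, 4-OSi trans to it | CCCCCC#CC[C@@]1(O)C=C[C@@H](O[Si](C)(C)C(C)(C)C)[C@@H]1CO[Si](CC)(CC)CC | intermediate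
9 | tert-butyldimethylsilyl ether of 8 at the tertiary oxygen (12-O-TBS, 9-O-TBS, 7-O-TES, oct-2-ynyl chain) | CCCCCC#CC[C@@]1(O[Si](C)(C)C(C)(C)C)C=C[C@@H](O[Si](C)(C)C(C)(C)C)[C@@H]1CO[Si](CC)(CC)CC | intermediate
10 | (Z)-oct-2-enyl analogue of 9 (cis C14=C15) | CCCCC/C=C\C[C@@]1(O[Si](C)(C)C(C)(C)C)C=C[C@@H](O[Si](C)(C)C(C)(C)C)[C@@H]1CO[Si](CC)(CC)CC | intermediate
11 | {2,5-bis(tert-butyldimethylsilyloxy)-2-[(Z)-oct-2-en-1-yl]cyclopent-3-en-1-yl}methanol (free 7-OH; ring configuration as in 10) | CCCCC/C=C\C[C@@]1(O[Si](C)(C)C(C)(C)C)C=C[C@@H](O[Si](C)(C)C(C)(C)C)[C@@H]1CO | intermediate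
12 | N,N-diisopropylcarbamate of 11 | CCCCC/C=C\C[C@@]1(O[Si](C)(C)C(C)(C)C)C=C[C@@H](O[Si](C)(C)C(C)(C)C)[C@@H]1COC(=O)N(C(C)C)C(C)C | intermediate
13 | methyl hex-5-ynoate | C#CCCCC(=O)OC | starting material
14 | methyl (Z)-6-(4,4,5,5-tetramethyl-1,3,2-dioxaborolan-2-yl)hex-5-enoate | COC(=O)CCC/C=C\B1OC(C)(C)C(C)(C)O1 | intermediate
15 | α-lithiated carbamate: 12 with lithium in place of the pro-S hydrogen at C7 (as its (−)-sparteine complex) | CCCCC/C=C\C[C@@]1(O[Si](C)(C)C(C)(C)C)C=C[C@@H](O[Si](C)(C)C(C)(C)C)[C@@H]1[C@H]([Li])OC(=O)N(C(C)C)C(C)C | intermediate (not isolated)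
16 | lithium boronate (ate) complex of 15 and 14; C7–B bond formed with retention, cis-alkenyl group still on boron | [Li+].CCCCC/C=C\C[C@@]1(O[Si](C)(C)C(C)(C)C)C=C[C@@H](O[Si](C)(C)C(C)(C)C)[C@@H]1[C@H]([B-]2(/C=C\CCCC(=O)OC)OC(C)(C)C(C)(C)O2)OC(=O)N(C(C)C)C(C)C | intermediate (not isolated)
17 | secondary allylic pinacol boronic ester; C7 bears boron, C8 and the cis C6=C5 alkenyl chain | CCCCC/C=C\C[C@@]1(O[Si](C)(C)C(C)(C)C)C=C[C@@H](O[Si](C)(C)C(C)(C)C)[C@@H]1[C@H](/C=C\CCCC(=O)OC)B1OC(C)(C)C(C)(C)O1 | intermediate (not isolated)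
18 | methyl (5Z,7S,14Z)-9,12-bis(tert-butyldimethylsilyloxy)-7-hydroxyprosta-5,10,14-trienoate (C8 and C12 as in the target; 9-O trans to C7) | CCCCC/C=C\C[C@@]1(O[Si](C)(C)C(C)(C)C)C=C[C@@H](O[Si](C)(C)C(C)(C)C)[C@@H]1[C@H](/C=C\CCCC(=O)OC)O | intermediate
19 | methyl (5Z,7S,14Z)-7-acetoxy-9,12-bis(tert-butyldimethylsilyloxy)prosta-5,10,14-trienoate | CCCCC/C=C\C[C@@]1(O[Si](C)(C)C(C)(C)C)C=C[C@@H](O[Si](C)(C)C(C)(C)C)[C@@H]1[C@H](/C=C\CCCC(=O)OC)OC(C)=O | intermediate
20 | methyl (5Z,7S,14Z)-7-acetoxy-12-(tert-butyldimethylsilyloxy)-9-hydroxyprosta-5,10,14-trienoate | CCCCC/C=C\C[C@@]1(O[Si](C)(C)C(C)(C)C)C=C[C@@H](O)[C@@H]1[C@H](/C=C\CCCC(=O)OC)OC(C)=O | intermediate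
21 | methyl (5Z,7S,14Z)-7-acetoxy-12-(tert-butyldimethylsilyloxy)-9-oxoprosta-5,10,14-trienoate (C8 and C12 as in the target) | CCCCC/C=C\C[C@@]1(O[Si](C)(C)C(C)(C)C)C=CC(=O)[C@@H]1[C@H](/C=C\CCCC(=O)OC)OC(C)=O | intermediate
22 | methyl (5Z,7S,14Z)-7-acetoxy-12-(tert-butyldimethylsilyloxy)-10-iodo-9-oxoprosta-5,10,14-trienoate | CCCCC/C=C\C[C@@]1(O[Si](C)(C)C(C)(C)C)C=C(I)C(=O)[C@@H]1[C@H](/C=C\CCCC(=O)OC)OC(C)=O | intermediate
23 | methyl (5Z,7S,8R,12S,14Z)-7-acetoxy-12-hydroxy-10-iodo-9-oxoprosta-5,10,14-trienoate (7-acetoxy-7,8-dihydroiodovulone I) | CCCCC/C=C\C[C@@]1(O)C=C(I)C(=O)[C@@H]1[C@H](/C=C\CCCC(=O)OC)OC(C)=O | target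

**Step count and risks**
Total step count: 14. Longest linear sequence: 13 steps (1 → 23 through steps 1–7 and 9–14; step 8 makes the second fragment).

Most likely to fail, first: step 9. The deprotonation at the hindered C7 methylene may be slow or may follow the substrate's own bias against the diamine. The organolithium may also add to the ester of 14, or the 1,2-shift may stall at the ate complex. The fallback sets out from 11 and comes back at 18. Alcohol 11 is oxidised with Dess–Martin periodinane (pyridine, CH2Cl2, 0 °C) to the aldehyde F1, which is used at once. F1 is joined by a Nozaki–Hiyama–Kishi coupling (CrCl2, catalytic NiCl2, DMSO/THF, rt) with methyl (Z)-6-iodohex-5-enoate F2. F2 is made from commercial methyl 5-oxopentanoate by Stork–Zhao olefination (Ph3P+CH2I I−, NaN(SiMe3)2, THF/DMPU, −78 °C). The alkenylchromium species should add with retention of the cis geometry and in the Felkin–Anh sense, anti to the quaternary C12, to give 18.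

Second: step 3. The zinc reagent may couple at its substituted terminus and give the allenyl carbinol, and the 9-silyloxy group may erode the facial selectivity set by the C8 substituent. The fallback sets out from 5 and comes back at 9. Zinc-mediated addition of propargyl bromide (the unsubstituted allenylzinc bromide is expected to give only the homopropargylic alcohol) should give the terminal alkyne F3, at which stage any C12 epimer would be separated. Silylation with tBuMe2SiOTf/2,6-lutidine gives the tertiary silyl ether F4. Deprotonation of the alkyne (n-BuLi, THF, −78 °C) and alkylation with 1-iodopentane (DMPU, −78 °C → rt) then gives 9.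

Third: step 13. Pyridine addition at the hindered C11 may be slow enough for base-induced loss of acetic acid across C7–C8, which would give the cross-conjugated trienone. The fallback sets out from 18 and comes back at 22.
- The 7-hydroxyl of 18 is masked as the 4-methoxybenzyl ether F5 (4-methoxybenzyl trichloroacetimidate, catalytic Sc(OTf)3, toluene, 0 °C).
- The 9-O-TBS group is removed as in step 11 to give the alcohol F6, and Dess–Martin oxidation gives the enone F7.
- Iodination as in step 13 gives the iodoenone F8, a β-alkoxy ketone that should be a far poorer elimination substrate.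
- DDQ (CH2Cl2/pH 7 buffer, 0 °C) releases the 7-alcohol F9.
- Brief acetylation (Ac2O, pyridine, 0 °C) gives 22.

**Further compounds**
F1 | step 9 | 2,5-bis(tert-butyldimethylsilyloxy)-2-[(Z)-oct-2-en-1-yl]cyclopent-3-ene-1-carbaldehyde (C7 aldehyde; ring configuration as in 11) | CCCCC/C=C\C[C@@]1(O[Si](C)(C)C(C)(C)C)C=C[C@@H](O[Si](C)(C)C(C)(C)C)[C@@H]1C=O
F2 | step 9 | methyl (Z)-6-iodohex-5-enoate | COC(=O)CCC/C=C\I
F3 | step 3 | 4-(tert-butyldimethylsilyloxy)-1-(prop-2-yn-1-yl)-5-[(triethylsilyloxy)methyl]cyclopent-2-en-1-ol (configuration as in 8) | C#CC[C@@]1(O)C=C[C@@H](O[Si](C)(C)C(C)(C)C)[C@@H]1CO[Si](CC)(CC)CC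
F4 | step 3 | tert-butyldimethylsilyl ether of F3 at the tertiary oxygen | C#CC[C@@]1(O[Si](C)(C)C(C)(C)C)C=C[C@@H](O[Si](C)(C)C(C)(C)C)[C@@H]1CO[Si](CC)(CC)CC
F5 | step 13 | 7-O-(4-methoxybenzyl) ether of 18 | CCCCC/C=C\C[C@@]1(O[Si](C)(C)C(C)(C)C)C=C[C@@H](O[Si](C)(C)C(C)(C)C)[C@@H]1[C@H](/C=C\CCCC(=O)OC)OCc1ccc(OC)cc1
F6 | step 13 | 9-hydroxy compound from F5 (12-O-TBS and 7-O-PMB kept) | CCCCC/C=C\C[C@@]1(O[Si](C)(C)C(C)(C)C)C=C[C@@H](O)[C@@H]1[C@H](/C=C\CCCC(=O)OC)OCc1ccc(OC)cc1
F7 | step 13 | 9-oxo enone from F6 | CCCCC/C=C\C[C@@]1(O[Si](C)(C)C(C)(C)C)C=CC(=O)[C@@H]1[C@H](/C=C\CCCC(=O)OC)OCc1ccc(OC)cc1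
F8 | step 13 | 10-iodo enone from F7 | CCCCC/C=C\C[C@@]1(O[Si](C)(C)C(C)(C)C)C=C(I)C(=O)[C@@H]1[C@H](/C=C\CCCC(=O)OC)OCc1ccc(OC)cc1
F9 | step 13 | 7-hydroxy-10-iodo enone (12-O-TBS kept) | CCCCC/C=C\C[C@@]1(O[Si](C)(C)C(C)(C)C)C=C(I)C(=O)[C@@H]1[C@H](/C=C\CCCC(=O)OC)O
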